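**Strategy.** Each sesquiterpenyl chain hangs from a quaternary carbon C3 that bears a methyl group, an aryl ring (ring A or ring B), the C1=C2 vinyl group and the C4–C5 arm. That carbon is treated as C3 of a 3-aryl-3-methylcyclopropene: enantioselective ring-opening/cross-metathesis with butyl vinyl ether cuts the ring C=C into the vinyl group and a C4=C5 enol ether (a masked C5 aldehyde) and sets the stereocentre in one operation. The precursor is the brominated, bis-MOM-protected ring A cyclopropene; ring B is opened likewise with the mirror-image catalyst. Each half is then extended at C5 by Negishi coupling with one (E)-alkenyl iodide, and the halves are joined by Ullmann etherification.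

Key step: step 8

Assumption: which antipode of the aryloxide ligand HOAr* gives the drawn sense of ring opening is settled by a pilot run with stereochemical correlation; step 8 uses the antipode that gives 10 and step 20 uses its mirror image.

Remark on descriptors: the enol ether arm outranks vinyl, so the ring A centre is (S) in 10 and (R) from 11 on, and the ring B centre is (R) in 28 and (S) from 29 on; no bond at either centre is broken.

**Step 1**
Reactants: 1 acetovanillone
Product: 2 1-(3-bromo-4-hydroxy-5-methoxyphenyl)ethanone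
Conditions: Br2 (1.05 equiv), AcOH, rt
Reagents that add atoms: bromine, BrBr
Why: Electrophilic aromatic bromination, in which the phenol directs ortho, its para position carries the acetyl group and the other ortho position carries OMe, so only C5 is open.

**Step 2**
Reactants: 2 1-(3-bromo-4-hydroxy-5-methoxyphenyl)ethanone
Product: 3 1-(3-bromo-4,5-dihydroxyphenyl)ethanone
Conditions: BBr3 (3 equiv), CH2Cl2, −78 °C → rt; H2O
Reagents that add atoms: none
Why: Lewis acid ether cleavage (BBr3 demethylation), in which bromide attacks the O-methyl group of the boron-bound anisole while ketone and aryl bromide are inert.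

**Step 3**
Reactants: 3 1-(3-bromo-4,5-dihydroxyphenyl)ethanone
Product: 4 1-[3-bromo-4,5-bis(methoxymethoxy)phenyl]ethanone
Conditions: MOMCl (3 equiv), iPr2NEt (4 equiv), CH2Cl2, 0 °C → rt
Reagents that add atoms: chloromethyl methyl ether, COCCl
Why: O-Alkylation of both phenols with the α-chloro ether (MOM acetal formation) gives a catechol protection that withstands ylides, carbenes, Grignard reagents, alkoxide bases, the molybdenum alkylidene and organozinc reagents.

**Step 4**
Reactants: 4 1-[3-bromo-4,5-bis(methoxymethoxy)phenyl]ethanone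
Product: 5 1-bromo-2,3-bis(methoxymethoxy)-5-(prop-1-en-2-yl)benzene
Conditions: Ph3PCH3Br, KOtBu, THF, 0 °C → rt
Reagents that add atoms: methyltriphenylphosphonium bromide, C[P+](c1ccccc1)(c1ccccc1)c1ccccc1.[Br-]
Why: Wittig methylenation of the aryl methyl ketone with the non-stabilised ylide.

**Step 5**
Reactants: 5 1-bromo-2,3-bis(methoxymethoxy)-5-(prop-1-en-2-yl)benzene
Product: 6 1-bromo-5-(2,2-dibromo-1-methylcyclopropyl)-2,3-bis(methoxymethoxy)benzene (racemic)
Conditions: CHBr3, 50% aq NaOH, BnEt3NCl (5 mol%), CH2Cl2, rt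
Reagents that add atoms: bromoform, BrC(Br)Br
Why: [2+1] Cycloaddition of dibromocarbene made under phase-transfer (Makosza) conditions to the electron-rich 1,1-disubstituted alkene; the racemic stereocentre is erased in step 7.

**Step 6**
Reactants: 6 1-bromo-5-(2,2-dibromo-1-methylcyclopropyl)-2,3-bis(methoxymethoxy)benzene
Product: 7 1-bromo-5-(2-bromo-1-methylcyclopropyl)-2,3-bis(methoxymethoxy)benzene (racemic, both diastereomers)
Conditions: EtMgBr (1.3 equiv), Ti(OiPr)4 (5 mol%), Et2O, rt
Reagents that add atoms: none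
Why: Titanium-catalysed hydrodebromination of a gem-dibromocyclopropane, with the ethyl group of the Grignard reagent as hydride source; the strained gem-dibromide should react far faster than the electron-rich aryl bromide, and both diastereomers serve step 7.

**Step 7**
Reactants: 7 1-bromo-5-(2-bromo-1-methylcyclopropyl)-2,3-bis(methoxymethoxy)benzene
Product: 8 3-[3-bromo-4,5-bis(methoxymethoxy)phenyl]-3-methylcyclopropene
Conditions: KOtBu (1.5 equiv), DMSO, rt
Reagents that add atoms: none
Why: Base-induced 1,2-dehydrobromination of the bromocyclopropane; the quaternary ring carbon keeps the double bond in the ring, and a small excess of base at rt should spare the aryl bromide.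

**Step 8**
Reactants: 8 3-[3-bromo-4,5-bis(methoxymethoxy)phenyl]-3-methylcyclopropene; 9 butyl vinyl ether
Product: 10 1-bromo-5-[(1Z,3S)-1-butoxy-3-methylpenta-1,4-dien-3-yl]-2,3-bis(methoxymethoxy)benzene
Conditions: Mo(N-2,6-iPr2C6H3)(CHCMe2Ph)(2,5-Me2C4H2N)(OAr*) (3 mol%, made in situ from Mo(N-2,6-iPr2C6H3)(CHCMe2Ph)(2,5-Me2C4H2N)2 and enantiopure HOAr*), 9 (10 equiv), C6H6, 22 °C; HOAr* = 3,3'-dibromo-2'-(tert-butyldimethylsilyloxy)-5,5',6,6',7,7',8,8'-octahydro-1,1'-binaphthalen-2-ol
Reagents that add atoms: none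
Why: Olefin metathesis through [2+2] cycloaddition and cycloreversion: the butoxymethylidene of hexavalent molybdenum that forms from the catalyst and 9 adds to the strained C=C of 8 on the face anti to the aryl group, the molybdacyclobutane opens with loss of ring strain to an alkylidene that already carries the CH=CHOBu arm, and metathesis of this alkylidene with a second molecule of 9 leaves the terminal vinyl group and returns the butoxymethylidene. The closest known reaction type is the enantioselective ring-opening/cross-metathesis of 3-aryl-3-methylcyclopropenes with enol ethers under monoaryloxide pyrrolide molybdenum alkylidenes. No ring is closed, since the only ring event is the opening of the three-membered ring. The quaternary stereocentre arises because the two olefinic carbons of 8 are enantiotopic, and the stereogenic molybdenum centre with its enantiopure aryloxide decides which of them receives the butoxymethylidene unit, here in the sense that gives (S)-10. The step needs this enantiotopic-carbon selectivity together with ring opening instead of oligomerisation: the two C3 substituents shield the opened alkylidene from a second cyclopropene, the excess of 9 captures it, and the aryl bromide and MOM acetals do not react with the alkylidene. The Z or E geometry of the enol ether has no consequence, because C5 becomes an aldehyde carbon in step 9.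

**Step 9**
Reactants: 10 1-bromo-5-[(1Z,3S)-1-butoxy-3-methylpenta-1,4-dien-3-yl]-2,3-bis(methoxymethoxy)benzene
Product: 12 (3R)-3-[3-bromo-4,5-bis(methoxymethoxy)phenyl]-3-methylpent-4-en-1-ol, via aldehyde 11 (not isolated)
Conditions: 0.5 M HCl, THF/H2O, 0 °C → rt; then NaHCO3, NaBH4, MeOH, 0 °C
Reagents that add atoms: water, O
Why: Acid-catalysed enol ether hydrolysis (protonation at C4, collapse of the hemiacetal at C5) followed by borohydride reduction of the aldehyde; the aryl MOM acetals and the aryl bromide should survive brief dilute acid, and the quaternary centre cannot epimerise.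

**Step 10**
Reactants: 12 (3R)-3-[3-bromo-4,5-bis(methoxymethoxy)phenyl]-3-methylpent-4-en-1-ol
Product: 13 1-bromo-5-[(3R)-5-iodo-3-methylpent-1-en-3-yl]-2,3-bis(methoxymethoxy)benzene
Conditions: I2, PPh3, imidazole, CH2Cl2, 0 °C → rt
Reagents that add atoms: iodine, [I][I]
Why: Appel-type iodination of the primary alcohol by displacement of the alkoxyphosphonium ion with iodide; imidazole buffers the acid so that the MOM acetals persist.

**Step 11**
Reactants: 14 6-methylhept-5-en-2-one
Product: 16 6-methylhept-5-en-1-yne, via enol phosphate 15 (not isolated)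
Conditions: LiN(iPr)2 (1.1 equiv), THF, −78 °C; ClP(O)(OEt)2; then LiN(iPr)2 (2.3 equiv), −78 °C → rt; H2O
Reagents that add atoms: none
Why: Conversion of a methyl ketone into a terminal alkyne: the kinetic enolate on the methyl side is trapped as the enol phosphate, which undergoes amide-induced elimination to the acetylide and is protonated on work-up.

**Step 12**
Reactants: 16 6-methylhept-5-en-1-yne
Product: 18 (1E)-1-iodo-2,6-dimethylhepta-1,5-diene, via alkenylalane 17 (not isolated)
Conditions: AlMe3 (2.5 equiv), Cp2ZrCl2 (0.25 equiv), CH2Cl2, 0 °C → rt; then I2, THF, −30 → 0 °C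
Reagents that add atoms: trimethylaluminium, C[Al](C)C; iodine, [I][I]
Why: Zirconium-catalysed carboalumination (Negishi carboalumination) adds methyl and aluminium syn across the terminal alkyne with aluminium at the terminal carbon, and iodinolysis with retention gives the (E)-alkenyl iodide.

**Step 13**
Reactants: 13 1-bromo-5-[(3R)-5-iodo-3-methylpent-1-en-3-yl]-2,3-bis(methoxymethoxy)benzene; 18 (1E)-1-iodo-2,6-dimethylhepta-1,5-diene
Product: 20 1-bromo-2,3-bis(methoxymethoxy)-5-[(3R,6E)-3,7,11-trimethyldodeca-1,6,10-trien-3-yl]benzene, via alkylzinc iodide 19 (not isolated)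
Conditions: Zn (dust, activated with BrCH2CH2Br and Me3SiCl), LiCl, THF, 30 °C; then 18 (1.3 equiv), PdCl2(dppf) (3 mol%), THF/DMF, rt
Reagents that add atoms: none
Why: Negishi cross-coupling: zinc inserts into the primary C–I bond but not into the electron-rich aryl C–Br bond, the alkylzinc iodide transmetalates to the alkenylpalladium iodide formed from 18 and zerovalent palladium with retention of the (E) geometry, oxidative addition to the alkenyl iodide at rt should be far faster than to the ortho-oxygenated aryl bromide, and the bidentate dppf ligand should make reductive elimination faster than β-hydride elimination.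

**Step 14**
Reactants: 21 2',3'-dihydroxyacetophenone
Product: 22 1-[2-hydroxy-3-{[2-(trimethylsilyl)ethoxy]methoxy}phenyl]ethanone
Conditions: NaH (2.1 equiv), THF/DMSO, 0 °C → rt; SEMCl (1.0 equiv)
Reagents that add atoms: 2-(trimethylsilyl)ethoxymethyl chloride, C[Si](C)(C)CCOCCl
Why: Regioselective O-alkylation of the catecholate dianion, in which the C3' phenoxide is neither delocalised into nor chelated by the acetyl group and is therefore the more nucleophilic oxygen.

**Step 15**
Reactants: 22 1-[2-hydroxy-3-{[2-(trimethylsilyl)ethoxy]methoxy}phenyl]ethanone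
Product: 23 1-[2-(methoxymethoxy)-3-{[2-(trimethylsilyl)ethoxy]methoxy}phenyl]ethanone
Conditions: NaH (1.1 equiv), MOMCl (1.3 equiv), DMF, 0 °C → rt
Reagents that add atoms: chloromethyl methyl ether, COCCl
Why: O-Alkylation of the sodium phenoxide (MOM acetal formation) overcomes the hydrogen bond to the acetyl group and gives two acetal ethers of which only the SEM group answers to fluoride.

**Step 16**
Reactants: 23 1-[2-(methoxymethoxy)-3-{[2-(trimethylsilyl)ethoxy]methoxy}phenyl]ethanone
Product: 24 2-(methoxymethoxy)-1-(prop-1-en-2-yl)-3-{[2-(trimethylsilyl)ethoxy]methoxy}benzene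
Conditions: Ph3PCH3Br, KOtBu, THF, 0 °C → rt
Reagents that add atoms: methyltriphenylphosphonium bromide, C[P+](c1ccccc1)(c1ccccc1)c1ccccc1.[Br-]
Why: Wittig methylenation, which tolerates the ortho substituent because the ylide is small and reactive.

**Step 17**
Reactants: 24 2-(methoxymethoxy)-1-(prop-1-en-2-yl)-3-{[2-(trimethylsilyl)ethoxy]methoxy}benzene
Product: 25 1-(2,2-dibromo-1-methylcyclopropyl)-2-(methoxymethoxy)-3-{[2-(trimethylsilyl)ethoxy]methoxy}benzene (racemic)
Conditions: CHBr3, 50% aq NaOH, BnEt3NCl (5 mol%), CH2Cl2, rt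
Reagents that add atoms: bromoform, BrC(Br)Br
Why: Phase-transfer dibromocarbene [2+1] cycloaddition to the only alkene present; both acetals are stable to aqueous base.

**Step 18**
Reactants: 25 1-(2,2-dibromo-1-methylcyclopropyl)-2-(methoxymethoxy)-3-{[2-(trimethylsilyl)ethoxy]methoxy}benzene
Product: 26 1-(2-bromo-1-methylcyclopropyl)-2-(methoxymethoxy)-3-{[2-(trimethylsilyl)ethoxy]methoxy}benzene (racemic, both diastereomers)
Conditions: EtMgBr (1.3 equiv), Ti(OiPr)4 (5 mol%), Et2O, rt
Reagents that add atoms: none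
Why: Titanium-catalysed hydrodebromination of the gem-dibromocyclopropane, as in step 6.

**Step 19**
Reactants: 26 1-(2-bromo-1-methylcyclopropyl)-2-(methoxymethoxy)-3-{[2-(trimethylsilyl)ethoxy]methoxy}benzene
Product: 27 3-[2-(methoxymethoxy)-3-{[2-(trimethylsilyl)ethoxy]methoxy}phenyl]-3-methylcyclopropene
Conditions: KOtBu (1.5 equiv), DMSO, rt
Reagents that add atoms: none
Why: Base-induced 1,2-dehydrobromination to the 3,3-disubstituted cyclopropene, as in step 7; MOM and SEM acetals are stable to alkoxide.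

**Step 20**
Reactants: 27 3-[2-(methoxymethoxy)-3-{[2-(trimethylsilyl)ethoxy]methoxy}phenyl]-3-methylcyclopropene; 9 butyl vinyl ether
Product: 28 1-[(1Z,3R)-1-butoxy-3-methylpenta-1,4-dien-3-yl]-2-(methoxymethoxy)-3-{[2-(trimethylsilyl)ethoxy]methoxy}benzene
Conditions: Mo(N-2,6-iPr2C6H3)(CHCMe2Ph)(2,5-Me2C4H2N)(OAr*) made from the mirror-image HOAr* (5 mol%), 9 (10 equiv), C6H6, 22 °C
Reagents that add atoms: none
Why: Enantioselective ring-opening/cross-metathesis as in step 8, in which the mirror-image aryloxide at the stereogenic molybdenum centre selects the other enantiotopic olefinic carbon and so sets the ring B centre in the opposite sense.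

**Step 21**
Reactants: 28 1-[(1Z,3R)-1-butoxy-3-methylpenta-1,4-dien-3-yl]-2-(methoxymethoxy)-3-{[2-(trimethylsilyl)ethoxy]methoxy}benzene
Product: 30 (3S)-3-[2-(methoxymethoxy)-3-{[2-(trimethylsilyl)ethoxy]methoxy}phenyl]-3-methylpent-4-en-1-ol, via aldehyde 29 (not isolated)
Conditions: 0.5 M HCl, THF/H2O, 0 °C → rt; then NaHCO3, NaBH4, MeOH, 0 °C
Reagents that add atoms: water, O
Why: Acid-catalysed enol ether hydrolysis followed by borohydride reduction, as in step 9; the aryl MOM and SEM acetals should survive brief dilute acid, and the quaternary centre cannot epimerise.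

**Step 22**
Reactants: 30 (3S)-3-[2-(methoxymethoxy)-3-{[2-(trimethylsilyl)ethoxy]methoxy}phenyl]-3-methylpent-4-en-1-ol
Product: 31 1-[(3S)-5-iodo-3-methylpent-1-en-3-yl]-2-(methoxymethoxy)-3-{[2-(trimethylsilyl)ethoxy]methoxy}benzene
Conditions: I2, PPh3, imidazole, CH2Cl2, 0 °C → rt
Reagents that add atoms: iodine, [I][I]
Why: Appel-type iodination of the primary alcohol, as in step 10; the buffered medium spares both acetals.

**Step 23**
Reactants: 31 1-[(3S)-5-iodo-3-methylpent-1-en-3-yl]-2-(methoxymethoxy)-3-{[2-(trimethylsilyl)ethoxy]methoxy}benzene; 18 (1E)-1-iodo-2,6-dimethylhepta-1,5-diene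
Product: 33 2-(methoxymethoxy)-1-[(3S,6E)-3,7,11-trimethyldodeca-1,6,10-trien-3-yl]-3-{[2-(trimethylsilyl)ethoxy]methoxy}benzene, via alkylzinc iodide 32 (not isolated)
Conditions: Zn (dust, activated with BrCH2CH2Br and Me3SiCl), LiCl, THF, 35 °C; then 18 (1.2 equiv), PdCl2(dppf) (3 mol%), THF/DMF, rt → 45 °C
Reagents that add atoms: none
Why: Negishi cross-coupling as in step 13, here without any aryl halide in the substrate, so that the alkylzinc iodide meets only the alkenylpalladium iodide formed from 18 and zerovalent palladium and couples with retention of the (E) geometry.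

**Step 24**
Reactants: 33 2-(methoxymethoxy)-1-[(3S,6E)-3,7,11-trimethyldodeca-1,6,10-trien-3-yl]-3-{[2-(trimethylsilyl)ethoxy]methoxy}benzene
Product: 34 2-(methoxymethoxy)-3-[(3S,6E)-3,7,11-trimethyldodeca-1,6,10-trien-3-yl]phenol
Conditions: Bu4NF (4 equiv), H2NCH2CH2NH2 (4 equiv), DMF, 60 °C; aq NH4Cl
Reagents that add atoms: none
Why: Fluoride-induced fragmentation of the SEM ether (attack at silicon, loss of ethene and formaldehyde), to which the MOM acetal and the alkenes are inert; ethylenediamine scavenges the formaldehyde.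

**Step 25**
Reactants: 20 1-bromo-2,3-bis(methoxymethoxy)-5-[(3R,6E)-3,7,11-trimethyldodeca-1,6,10-trien-3-yl]benzene; 34 2-(methoxymethoxy)-3-[(3S,6E)-3,7,11-trimethyldodeca-1,6,10-trien-3-yl]phenol
Product: 35 5-[(3R,6E)-3,7,11-trimethyldodeca-1,6,10-trien-3-yl]-1-{2-(methoxymethoxy)-3-[(3S,6E)-3,7,11-trimethyldodeca-1,6,10-trien-3-yl]phenoxy}-2,3-bis(methoxymethoxy)benzene
Conditions: 34 (1.2 equiv), CuI (10 mol%), picolinic acid (20 mol%), K3PO4 (2 equiv), DMSO, 90 °C
Reagents that add atoms: none
Why: Ullmann-type copper-catalysed diaryl ether synthesis, in which the copper phenoxide of 34 activates the C–Br bond of 20 and C–O reductive elimination follows; MOM acetals and the unconjugated alkenes are stable to the basic medium.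

**Step 26**
Reactants: 35 the tris(methoxymethyl) ether of step 25
Product: 36 5-[(3R,6E)-3,7,11-trimethyldodeca-1,6,10-trien-3-yl]-3-{2-hydroxy-3-[(3S,6E)-3,7,11-trimethyldodeca-1,6,10-trien-3-yl]phenoxy}benzene-1,2-diol (CNP0325484.1)
Conditions: HCl (0.5 M, from AcCl), MeOH/THF, 0 °C → rt
Reagents that add atoms: none
Why: Acid-catalysed acetal exchange (MOM methanolysis) frees the three phenols as dimethoxymethane; dilute acid at rt is chosen so that the trisubstituted alkenes are not protonated.

**Compound list**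
1 | acetovanillone | CC(=O)c1ccc(O)c(OC)c1 | starting material
2 | 1-(3-bromo-4-hydroxy-5-methoxyphenyl)ethanone | CC(=O)c1cc(Br)c(O)c(OC)c1 | intermediate
3 | 1-(3-bromo-4,5-dihydroxyphenyl)ethanone | CC(=O)c1cc(O)c(O)c(Br)c1 | intermediate
4 | 1-[3-bromo-4,5-bis(methoxymethoxy)phenyl]ethanone | CC(=O)c1cc(OCOC)c(OCOC)c(Br)c1 | intermediate
5 | 1-bromo-2,3-bis(methoxymethoxy)-5-(prop-1-en-2-yl)benzene | C=C(C)c1cc(OCOC)c(OCOC)c(Br)c1 | intermediate
6 | 1-bromo-5-(2,2-dibromo-1-methylcyclopropyl)-2,3-bis(methoxymethoxy)benzene, racemic | CC1(CC1(Br)Br)c1cc(OCOC)c(OCOC)c(Br)c1 | intermediate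
7 | 1-bromo-5-(2-bromo-1-methylcyclopropyl)-2,3-bis(methoxymethoxy)benzene, racemic, both diastereomers | CC1(CC1Br)c1cc(OCOC)c(OCOC)c(Br)c1 | intermediate
8 | 3-[3-bromo-4,5-bis(methoxymethoxy)phenyl]-3-methylcyclopropene | CC1(C=C1)c1cc(OCOC)c(OCOC)c(Br)c1 | intermediate
9 | butyl vinyl ether | C=COCCCC | starting material
10 | 1-bromo-5-[(1Z,3S)-1-butoxy-3-methylpenta-1,4-dien-3-yl]-2,3-bis(methoxymethoxy)benzene | C=C[C@@](C)(/C=C\OCCCC)c1cc(OCOC)c(OCOC)c(Br)c1 | intermediate
11 | (3R)-3-[3-bromo-4,5-bis(methoxymethoxy)phenyl]-3-methylpent-4-enal | C=C[C@@](C)(CC=O)c1cc(OCOC)c(OCOC)c(Br)c1 | intermediate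
12 | (3R)-3-[3-bromo-4,5-bis(methoxymethoxy)phenyl]-3-methylpent-4-en-1-ol | C=C[C@@](C)(CCO)c1cc(OCOC)c(OCOC)c(Br)c1 | intermediate
13 | 1-bromo-5-[(3R)-5-iodo-3-methylpent-1-en-3-yl]-2,3-bis(methoxymethoxy)benzene | C=C[C@@](C)(CCI)c1cc(OCOC)c(OCOC)c(Br)c1 | intermediate
14 | 6-methylhept-5-en-2-one | CC(=O)CCC=C(C)C | starting material
15 | diethyl 6-methylhepta-1,5-dien-2-yl phosphate | C=C(CCC=C(C)C)OP(=O)(OCC)OCC | intermediate
16 | 6-methylhept-5-en-1-yne | C#CCCC=C(C)C | intermediate
17 | [(1E)-2,6-dimethylhepta-1,5-dien-1-yl]dimethylalane | C[Al](C)/C=C(\C)CCC=C(C)C | intermediate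
18 | (1E)-1-iodo-2,6-dimethylhepta-1,5-diene | I/C=C(\C)CCC=C(C)C | intermediate
19 | {(3R)-3-[3-bromo-4,5-bis(methoxymethoxy)phenyl]-3-methylpent-4-en-1-yl}zinc iodide | C=C[C@@](C)(CC[Zn]I)c1cc(OCOC)c(OCOC)c(Br)c1 | intermediate
20 | 1-bromo-2,3-bis(methoxymethoxy)-5-[(3R,6E)-3,7,11-trimethyldodeca-1,6,10-trien-3-yl]benzene | C=C[C@@](C)(CC/C=C(\C)CCC=C(C)C)c1cc(OCOC)c(OCOC)c(Br)c1 | intermediate
21 | 2',3'-dihydroxyacetophenone | CC(=O)c1cccc(O)c1O | starting material
22 | 1-[2-hydroxy-3-{[2-(trimethylsilyl)ethoxy]methoxy}phenyl]ethanone | CC(=O)c1cccc(OCOCC[Si](C)(C)C)c1O | intermediate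
23 | 1-[2-(methoxymethoxy)-3-{[2-(trimethylsilyl)ethoxy]methoxy}phenyl]ethanone | CC(=O)c1cccc(OCOCC[Si](C)(C)C)c1OCOC | intermediate
24 | 2-(methoxymethoxy)-1-(prop-1-en-2-yl)-3-{[2-(trimethylsilyl)ethoxy]methoxy}benzene | C=C(C)c1cccc(OCOCC[Si](C)(C)C)c1OCOC | intermediate
25 | 1-(2,2-dibromo-1-methylcyclopropyl)-2-(methoxymethoxy)-3-{[2-(trimethylsilyl)ethoxy]methoxy}benzene, racemic | CC1(CC1(Br)Br)c1cccc(OCOCC[Si](C)(C)C)c1OCOC | intermediate
26 | 1-(2-bromo-1-methylcyclopropyl)-2-(methoxymethoxy)-3-{[2-(trimethylsilyl)ethoxy]methoxy}benzene, racemic, both diastereomers | CC1(CC1Br)c1cccc(OCOCC[Si](C)(C)C)c1OCOC | intermediate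
27 | 3-[2-(methoxymethoxy)-3-{[2-(trimethylsilyl)ethoxy]methoxy}phenyl]-3-methylcyclopropene | CC1(C=C1)c1cccc(OCOCC[Si](C)(C)C)c1OCOC | intermediate
28 | 1-[(1Z,3R)-1-butoxy-3-methylpenta-1,4-dien-3-yl]-2-(methoxymethoxy)-3-{[2-(trimethylsilyl)ethoxy]methoxy}benzene | C=C[C@](C)(/C=C\OCCCC)c1cccc(OCOCC[Si](C)(C)C)c1OCOC | intermediate
29 | (3S)-3-[2-(methoxymethoxy)-3-{[2-(trimethylsilyl)ethoxy]methoxy}phenyl]-3-methylpent-4-enal | C=C[C@](C)(CC=O)c1cccc(OCOCC[Si](C)(C)C)c1OCOC | intermediate
30 | (3S)-3-[2-(methoxymethoxy)-3-{[2-(trimethylsilyl)ethoxy]methoxy}phenyl]-3-methylpent-4-en-1-ol | C=C[C@](C)(CCO)c1cccc(OCOCC[Si](C)(C)C)c1OCOC | intermediate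
31 | 1-[(3S)-5-iodo-3-methylpent-1-en-3-yl]-2-(methoxymethoxy)-3-{[2-(trimethylsilyl)ethoxy]methoxy}benzene | C=C[C@](C)(CCI)c1cccc(OCOCC[Si](C)(C)C)c1OCOC | intermediate
32 | {(3S)-3-[2-(methoxymethoxy)-3-{[2-(trimethylsilyl)ethoxy]methoxy}phenyl]-3-methylpent-4-en-1-yl}zinc iodide | C=C[C@](C)(CC[Zn]I)c1cccc(OCOCC[Si](C)(C)C)c1OCOC | intermediate
33 | 2-(methoxymethoxy)-1-[(3S,6E)-3,7,11-trimethyldodeca-1,6,10-trien-3-yl]-3-{[2-(trimethylsilyl)ethoxy]methoxy}benzene | C=C[C@](C)(CC/C=C(\C)CCC=C(C)C)c1cccc(OCOCC[Si](C)(C)C)c1OCOC | intermediate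
34 | 2-(methoxymethoxy)-3-[(3S,6E)-3,7,11-trimethyldodeca-1,6,10-trien-3-yl]phenol | C=C[C@](C)(CC/C=C(\C)CCC=C(C)C)c1cccc(O)c1OCOC | intermediate
35 | 5-[(3R,6E)-3,7,11-trimethyldodeca-1,6,10-trien-3-yl]-1-{2-(methoxymethoxy)-3-[(3S,6E)-3,7,11-trimethyldodeca-1,6,10-trien-3-yl]phenoxy}-2,3-bis(methoxymethoxy)benzene | C=C[C@@](C)(CC/C=C(\C)CCC=C(C)C)c1cc(OCOC)c(OCOC)c(Oc2cccc([C@](C)(C=C)CC/C=C(\C)CCC=C(C)C)c2OCOC)c1 | intermediate
36 | 5-[(3R,6E)-3,7,11-trimethyldodeca-1,6,10-trien-3-yl]-3-{2-hydroxy-3-[(3S,6E)-3,7,11-trimethyldodeca-1,6,10-trien-3-yl]phenoxy}benzene-1,2-diol | C=C[C@@](C)(CC/C=C(\C)CCC=C(C)C)c1cc(O)c(O)c(Oc2cccc([C@](C)(C=C)CC/C=C(\C)CCC=C(C)C)c2O)c1 | target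

**Step count.** Total: 26 steps. Longest linear sequence: 13 steps (steps 1–10, 13, 25, 26; the ring B branch, steps 14–26, is equally long).

**Three steps most likely to fail**

1. Step 20. Process: the ortho MOM ether beside the cyclopropene carbon may crowd or bind the molybdenum centre, so that turnover is slow and the two enantiotopic olefinic carbons are poorly distinguished. Fallback: setting out from 27 and 9, the ring opening is run with the same complex made from racemic HOAr*, which should give the racemic enol ether F1. Preparative supercritical-fluid chromatography on a chiral stationary phase (for example cellulose tris(3,5-dimethylphenylcarbamate)) separates the enantiomers, and the (R) enantiomer comes back to the route at 28. Stereocontrol then rests on separation instead of catalysis.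

2. Step 13. Process: once the alkenyl iodide runs low, zerovalent palladium may add to the aryl C–Br bond, so that the alkylzinc of one molecule couples with the aryl bromide of another and oligomers form. Fallback: the bromide is consumed before the chain is built. Setting out from 10, Ullmann coupling with the phenol 34 under the conditions of step 25 should give the mono(enol ether) diaryl ether F2. Hydrolysis (0.5 M HCl, THF/H2O) to the aldehyde F3 and NaBH4 reduction give the alcohol F4, and iodination (I2, PPh3, imidazole) gives the iodide F5. Zinc insertion (Zn, LiCl, THF) gives the alkylzinc iodide F6, and its Negishi coupling with 18 [PdCl2(dppf), THF/DMF] comes back to the route at 35.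

3. Step 25. Process: slow activation of the electron-rich, ortho-oxygenated C–Br bond by copper, with protodebromination of 20 and oxidative decay of the phenoxide competing. Fallback: setting out from 20, bromine–lithium exchange (n-BuLi, THF, −78 °C) gives the aryllithium F7, which is trapped with B(OMe)3 and hydrolysed on NH4Cl work-up to the arylboronic acid F8. Oxidative Chan–Lam coupling of F8 with 34 [Cu(OAc)2, pyridine, 4 Å molecular sieves, CH2Cl2, air, rt] makes ring A the nucleophilic partner and comes back to the route at 35.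

**Further compounds**
F1 | step 20 | racemic 1-[(1Z)-1-butoxy-3-methylpenta-1,4-dien-3-yl]-2-(methoxymethoxy)-3-{[2-(trimethylsilyl)ethoxy]methoxy}benzene | C=CC(C)(/C=C\OCCCC)c1cccc(OCOCC[Si](C)(C)C)c1OCOC
F2 | step 13 | 5-[(1Z,3S)-1-butoxy-3-methylpenta-1,4-dien-3-yl]-2,3-bis(methoxymethoxy)-1-{2-(methoxymethoxy)-3-[(3S,6E)-3,7,11-trimethyldodeca-1,6,10-trien-3-yl]phenoxy}benzene | C=C[C@@](C)(/C=C\OCCCC)c1cc(OCOC)c(OCOC)c(Oc2cccc([C@](C)(C=C)CC/C=C(\C)CCC=C(C)C)c2OCOC)c1
F3 | step 13 | (3R)-3-{3,4-bis(methoxymethoxy)-5-[2-(methoxymethoxy)-3-((3S,6E)-3,7,11-trimethyldodeca-1,6,10-trien-3-yl)phenoxy]phenyl}-3-methylpent-4-enal | C=C[C@@](C)(CC=O)c1cc(OCOC)c(OCOC)c(Oc2cccc([C@](C)(C=C)CC/C=C(\C)CCC=C(C)C)c2OCOC)c1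
F4 | step 13 | (3R)-3-{3,4-bis(methoxymethoxy)-5-[2-(methoxymethoxy)-3-((3S,6E)-3,7,11-trimethyldodeca-1,6,10-trien-3-yl)phenoxy]phenyl}-3-methylpent-4-en-1-ol | C=C[C@@](C)(CCO)c1cc(OCOC)c(OCOC)c(Oc2cccc([C@](C)(C=C)CC/C=C(\C)CCC=C(C)C)c2OCOC)c1
F5 | step 13 | 5-[(3R)-5-iodo-3-methylpent-1-en-3-yl]-2,3-bis(methoxymethoxy)-1-{2-(methoxymethoxy)-3-[(3S,6E)-3,7,11-trimethyldodeca-1,6,10-trien-3-yl]phenoxy}benzene | C=C[C@@](C)(CCI)c1cc(OCOC)c(OCOC)c(Oc2cccc([C@](C)(C=C)CC/C=C(\C)CCC=C(C)C)c2OCOC)c1
F6 | step 13 | {(3R)-3-{3,4-bis(methoxymethoxy)-5-[2-(methoxymethoxy)-3-((3S,6E)-3,7,11-trimethyldodeca-1,6,10-trien-3-yl)phenoxy]phenyl}-3-methylpent-4-en-1-yl}zinc iodide | C=C[C@@](C)(CC[Zn]I)c1cc(OCOC)c(OCOC)c(Oc2cccc([C@](C)(C=C)CC/C=C(\C)CCC=C(C)C)c2OCOC)c1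
F7 | step 25 | {2,3-bis(methoxymethoxy)-5-[(3R,6E)-3,7,11-trimethyldodeca-1,6,10-trien-3-yl]phenyl}lithium | C=C[C@@](C)(CC/C=C(\C)CCC=C(C)C)c1cc(OCOC)c(OCOC)c([Li])c1
F8 | step 25 | {2,3-bis(methoxymethoxy)-5-[(3R,6E)-3,7,11-trimethyldodeca-1,6,10-trien-3-yl]phenyl}boronic acid | C=C[C@@](C)(CC/C=C(\C)CCC=C(C)C)c1cc(OCOC)c(OCOC)c(B(O)O)c1
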